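**Retrosynthetic overview**

1. Cyclointegrin is a 5-hydroxy-7-methoxyflavone (ring A, pyranone ring, ring B) in which C3 and the 2'-oxygen are bridged by CH2–CH2–C(CH3)2 into an eight-membered oxocine ring; it has no stereocentre.
2. The pyranone ring is formed last: the O1–C2 bond is disconnected to an o-hydroxyaryl 1,3-diketone, closed by cyclodehydration after global debenzylation.
3. The oxocine ring is formed before it: the C3–CH2 bond is disconnected, to be made by an 8-endo-trig oxidative radical cyclisation of an acyclic 1,3-diketone onto the terminal CH2 of a 2'-O-(1,1-dimethylallyl) ether.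
4. Enabling feature: C3 lies between C2 and C4, both carbonyl carbons at the diketone level, so Mn(OAc)3 generates an electrophilic radical exactly there. The ring B oxygen carries C(CH3)2, which leaves the alkene one accessible terminus and no allylic hydrogen, and ring B holds this chain ortho to the C2 carbonyl.
5. The diketone comes from a Claisen condensation of the ring A acetophenone with the ring B salicylate, whose tertiary aryl ether is set by copper-catalysed propargylation and Lindlar reduction.

Key step: step 6

Remark: the one stereocentre that appears after the key step is formed as a racemate and becomes sp2 when the pyranone ring closes, so no stereocontrol is required anywhere.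

**Route**

Step 1
Reactants: 1 1-(2,6-dihydroxy-4-methoxyphenyl)ethan-1-one; 2 benzyl bromide
Product: 3 1-[2,6-bis(benzyloxy)-4-methoxyphenyl]ethan-1-one
Conditions: BnBr (2.4 equiv), K2CO3 (3 equiv), DMF, 70 °C
Reagents that add atoms: benzyl bromide, BrCc1ccccc1
Why: Williamson etherification, in which warm DMF with excess bromide should alkylate both ketone-chelated phenols and so mask the two ring A hydroxyls (one the future O1, one the future 5-OH) against trivalent manganese.

Step 2
Reactants: 4 methyl 2,4-dihydroxybenzoate; 2 benzyl bromide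
Product: 5 methyl 4-(benzyloxy)-2-hydroxybenzoate
Conditions: BnBr (1.05 equiv), K2CO3 (1.2 equiv), acetone, reflux
Reagents that add atoms: benzyl bromide, BrCc1ccccc1
Why: Williamson etherification that should be selective for the 4-hydroxyl, because the 2-hydroxyl is hydrogen-bonded to the ester and much less nucleophilic.

Step 3
Reactants: 5 methyl 4-(benzyloxy)-2-hydroxybenzoate; 6 3-chloro-3-methylbut-1-yne
Product: 7 methyl 4-(benzyloxy)-2-[(2-methylbut-3-yn-2-yl)oxy]benzoate
Conditions: 3-chloro-3-methylbut-1-yne (2 equiv), DBU (2 equiv), CuCl2·2H2O (1 mol%), MeCN, 0 °C to rt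
Reagents that add atoms: 3-chloro-3-methylbut-1-yne, CC(C)(Cl)C#C
Why: copper-catalysed propargylic substitution, in which a copper acetylide/allenylidene species lets the phenoxide form the tertiary aryl ether without a direct displacement at a tertiary carbon.

Step 4
Reactants: 7 methyl 4-(benzyloxy)-2-[(2-methylbut-3-yn-2-yl)oxy]benzoate
Product: 8 methyl 4-(benzyloxy)-2-[(2-methylbut-3-en-2-yl)oxy]benzoate
Conditions: H2 (1 atm), Pd/CaCO3 poisoned with Pb(OAc)2 (Lindlar catalyst), quinoline, EtOAc, rt
Reagents that add atoms: none
Why: Lindlar semi-hydrogenation should stop at the terminal alkene and leave the benzyl ether and ester untouched.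

Step 5
Reactants: 3 1-[2,6-bis(benzyloxy)-4-methoxyphenyl]ethan-1-one; 8 methyl 4-(benzyloxy)-2-[(2-methylbut-3-en-2-yl)oxy]benzoate
Product: 9 1-[2,6-bis(benzyloxy)-4-methoxyphenyl]-3-{4-(benzyloxy)-2-[(2-methylbut-3-en-2-yl)oxy]phenyl}propane-1,3-dione
Conditions: NaH (3 equiv), THF, 0 to 60 °C; then cold dilute aq. HCl to pH 5
Reagents that add atoms: none
Why: crossed Claisen condensation in which only ketone 3 can enolise and ester 8 cannot, driven to completion by deprotonation of the 1,3-diketone product, at a temperature below that of aromatic Claisen rearrangement of the allyl aryl ether.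

Step 6
Reactants: 9 1-[2,6-bis(benzyloxy)-4-methoxyphenyl]-3-{4-(benzyloxy)-2-[(2-methylbut-3-en-2-yl)oxy]phenyl}propane-1,3-dione
Product: 10 5-[2,6-bis(benzyloxy)-4-methoxybenzoyl]-9-(benzyloxy)-2,2-dimethyl-2,3,4,5-tetrahydro-6H-1-benzoxocin-6-one (racemic)
Conditions: Mn(OAc)3·2H2O (2.2 equiv), degassed EtOH (0.01 M), Ar, 40 °C
Reagents that add atoms: none
Why: Mn(OAc)3 binds the enolised 1,3-diketone and inner-sphere electron transfer gives an electrophilic radical on the central carbon between the two carbonyls, which adds to the terminal CH2 of the 1,1-dimethylallyl ether; the secondary alkyl radical so formed is not oxidised by trivalent manganese and takes a hydrogen atom from ethanol, whose 1-hydroxyethyl radical is oxidised to acetaldehyde by the second equivalent. The closest known reaction type is the Mn(OAc)3-mediated oxidative free-radical cyclisation of unsaturated 1,3-dicarbonyl compounds, together with the 8-endo cyclisations reported for alpha-carbonyl radicals whose carbonyl lies inside the forming ring. The one ring closed is the eight-membered oxocine ring, in the 8-endo-trig mode. The new stereocentre (the diketone methine) is formed without control as a racemate and is erased in step 7. The step needs 8-endo over 7-exo attack and cyclisation over dimerisation: the internal alkene carbon is neopentylic next to the O–C(CH3)2 carbon so only the terminal carbon is accessible, there is no allylic hydrogen to abstract, and ring B, the gem-dimethyl group and the in-ring carbonyl pre-organise the chain. High dilution and the absence of any hydride donor give the long-lived manganese-enolate radical time for a slow medium-ring closure, and 40 °C avoids aromatic Claisen rearrangement.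

Step 7
Reactants: 10 5-[2,6-bis(benzyloxy)-4-methoxybenzoyl]-9-(benzyloxy)-2,2-dimethyl-2,3,4,5-tetrahydro-6H-1-benzoxocin-6-one
Product: 12 cyclointegrin, via tris-phenol diketone 11 (not isolated)
Conditions: H2 (1 atm), 10% Pd/C, EtOAc–MeOH, rt; filter; then p-TsOH·H2O (0.2 equiv), MeOH, 50 °C
Reagents that add atoms: none
Why: hydrogenolysis of the three benzyl ethers followed by acid-catalysed cyclodehydration (a ring A hydroxyl adds to the benzoxocinone carbonyl and water is lost) should give the 4-pyranone; ring A is symmetric so either hydroxyl gives the same flavone, and the other remains as the chelated 5-OH.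

**Compound list**

1 | 1-(2,6-dihydroxy-4-methoxyphenyl)ethan-1-one | CC(=O)c1c(O)cc(OC)cc1O | starting material
2 | benzyl bromide | BrCc1ccccc1 | starting material
3 | 1-[2,6-bis(benzyloxy)-4-methoxyphenyl]ethan-1-one | CC(=O)c1c(OCc2ccccc2)cc(OC)cc1OCc1ccccc1 | intermediate
4 | methyl 2,4-dihydroxybenzoate | COC(=O)c1ccc(O)cc1O | starting material
5 | methyl 4-(benzyloxy)-2-hydroxybenzoate | COC(=O)c1ccc(OCc2ccccc2)cc1O | intermediate
6 | 3-chloro-3-methylbut-1-yne | CC(C)(Cl)C#C | starting material
7 | methyl 4-(benzyloxy)-2-[(2-methylbut-3-yn-2-yl)oxy]benzoate | COC(=O)c1ccc(OCc2ccccc2)cc1OC(C)(C)C#C | intermediate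
8 | methyl 4-(benzyloxy)-2-[(2-methylbut-3-en-2-yl)oxy]benzoate | COC(=O)c1ccc(OCc2ccccc2)cc1OC(C)(C)C=C | intermediate
9 | 1-[2,6-bis(benzyloxy)-4-methoxyphenyl]-3-{4-(benzyloxy)-2-[(2-methylbut-3-en-2-yl)oxy]phenyl}propane-1,3-dione | C=CC(C)(C)Oc1cc(OCc2ccccc2)ccc1C(=O)CC(=O)c1c(OCc2ccccc2)cc(OC)cc1OCc1ccccc1 | intermediate
10 | 5-[2,6-bis(benzyloxy)-4-methoxybenzoyl]-9-(benzyloxy)-2,2-dimethyl-2,3,4,5-tetrahydro-6H-1-benzoxocin-6-one (racemic) | CC1(C)CCC(C(=O)c2c(OCc3ccccc3)cc(OC)cc2OCc2ccccc2)C(=O)c2ccc(OCc3ccccc3)cc2O1 | intermediate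
11 | 5-(2,6-dihydroxy-4-methoxybenzoyl)-9-hydroxy-2,2-dimethyl-2,3,4,5-tetrahydro-6H-1-benzoxocin-6-one (racemic, not isolated) | CC1(C)CCC(C(=O)c2c(O)cc(OC)cc2O)C(=O)c2ccc(O)cc2O1 | intermediate
12 | cyclointegrin | COc1cc(O)c2c(=O)c3c(oc2c1)-c1ccc(O)cc1OC(C)(C)CC3 | target

**Step count and risks**

Total: 7 steps. Longest linear sequence: 6 steps (steps 2, 3, 4, 5, 6, 7).

Step 6 (most likely to fail). The eight-membered closure may be too slow, so that the diketone radical dimerises or returns to 9, or the adduct radical may fragment by loss of the aryloxyl radical (cleavage of the tertiary ether) before it is quenched by hydrogen transfer. The fallback forms the same bond by a polar, two-electron closure. It sets out from 8: anti-Markovnikov hydroboration–oxidation (9-BBN, THF; then NaBO3·4H2O) should give the primary alcohol methyl 4-(benzyloxy)-2-[(4-hydroxy-2-methylbutan-2-yl)oxy]benzoate F1. An Appel reaction (PPh3, CCl4) should convert it into methyl 4-(benzyloxy)-2-[(4-chloro-2-methylbutan-2-yl)oxy]benzoate F2. Claisen condensation of F2 with 3 (NaH, THF) should give 1-[2,6-bis(benzyloxy)-4-methoxyphenyl]-3-{4-(benzyloxy)-2-[(4-chloro-2-methylbutan-2-yl)oxy]phenyl}propane-1,3-dione F3. Finkelstein-assisted intramolecular C-alkylation of its enolate (NaI, Cs2CO3, MeCN, high dilution, 60 °C) should then close the ring and return to the route at 10.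

Step 5. Acyl transfer to the hindered, electron-rich ortho-alkoxy ester may be slower than self-condensation of the ketone or retro-Claisen cleavage of the product. The fallback replaces acylation by aldol addition and oxidation. It sets out from 8: reduction (LiAlH4, THF, 0 °C) should give {4-(benzyloxy)-2-[(2-methylbut-3-en-2-yl)oxy]phenyl}methanol F4, and oxidation (MnO2, CH2Cl2) should give 4-(benzyloxy)-2-[(2-methylbut-3-en-2-yl)oxy]benzaldehyde F5. Aldol addition of the lithium enolate of 3 (LiN(iPr)2, THF, −78 °C) should give racemic 1-[2,6-bis(benzyloxy)-4-methoxyphenyl]-3-{4-(benzyloxy)-2-[(2-methylbut-3-en-2-yl)oxy]phenyl}-3-hydroxypropan-1-one F6. Dess–Martin oxidation of F6 returns to the route at 9.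

Step 3. O-alkylation of the hydrogen-bonded, ortho-ester phenoxide at a tertiary propargylic centre may be outrun by elimination of the chloride to the enyne or by C-propargylation. The fallback uses a Tsuji–Trost O-allylation instead. It sets out from 5: methyl 2-methylbut-3-en-2-yl carbonate F7 (prepared from 2-methylbut-3-en-2-ol, n-BuLi and methyl chloroformate) with Pd(PPh3)4 (zerovalent palladium) in THF at 0 °C should attack at the more substituted allyl terminus and give the branched ether directly. This returns to the route at 8, bypassing 7 and step 4.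

**Further compounds**

F1 | step 6 | methyl 4-(benzyloxy)-2-[(4-hydroxy-2-methylbutan-2-yl)oxy]benzoate | COC(=O)c1ccc(OCc2ccccc2)cc1OC(C)(C)CCO
F2 | step 6 | methyl 4-(benzyloxy)-2-[(4-chloro-2-methylbutan-2-yl)oxy]benzoate | COC(=O)c1ccc(OCc2ccccc2)cc1OC(C)(C)CCCl
F3 | step 6 | 1-[2,6-bis(benzyloxy)-4-methoxyphenyl]-3-{4-(benzyloxy)-2-[(4-chloro-2-methylbutan-2-yl)oxy]phenyl}propane-1,3-dione | ClCCC(C)(C)Oc1cc(OCc2ccccc2)ccc1C(=O)CC(=O)c1c(OCc2ccccc2)cc(OC)cc1OCc1ccccc1
F4 | step 5 | {4-(benzyloxy)-2-[(2-methylbut-3-en-2-yl)oxy]phenyl}methanol | OCc1ccc(OCc2ccccc2)cc1OC(C)(C)C=C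
F5 | step 5 | 4-(benzyloxy)-2-[(2-methylbut-3-en-2-yl)oxy]benzaldehyde | O=Cc1ccc(OCc2ccccc2)cc1OC(C)(C)C=C
F6 | step 5 | 1-[2,6-bis(benzyloxy)-4-methoxyphenyl]-3-{4-(benzyloxy)-2-[(2-methylbut-3-en-2-yl)oxy]phenyl}-3-hydroxypropan-1-one (racemic) | C=CC(C)(C)Oc1cc(OCc2ccccc2)ccc1C(O)CC(=O)c1c(OCc2ccccc2)cc(OC)cc1OCc1ccccc1
F7 | step 3 | methyl 2-methylbut-3-en-2-yl carbonate | COC(=O)OC(C)(C)C=C
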